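**Retrosynthetic overview**

1. The target is traced back (acetylation, ester reduction, B-alkyl Suzuki–Miyaura coupling at C12–C13) to a bicyclic acid with a vinyl group on C9; the vinyl carbon C11 is carried through the ring construction as a methyl ester.
2. Both rings are disconnected at once by a double ring-closing metathesis of an acyclic tetraene: ring B through C6=C7 (hydrogenated afterwards to the C6–C7 single bond) and ring A through C1=C10. The enabling feature is that rings A and B share only the C5–C10 bond, C10 is already sp2 in the target (C1=C10), and C6/C7 are adjacent unsubstituted ring CH2 groups, so the bicycle is two cyclohexenes hinged on C5–C10.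
3. The tetraene comes from a γ-menthyloxybutenolide: rhodium-catalysed 1,4-addition of a C7–C11 alkenylboronate (C5–C10 bond, anti to the acetal), butenylation then methylation of the lactone enolate (C4), and conversion of the acetal carbon into the C6 vinyl group.
4. The alkenylboronate comes from an enol triflate of a β-keto ester whose C8/C9 stereodiad is set by a dianionic Carroll rearrangement of (2S,3Z)-pent-3-en-2-yl 2-methylacetoacetate.
5. Order of ring formation: a temporary γ-lactone first, then rings B and A together in the key step; no ring of the target exists before it.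

Key step: step 13

Remark on the chemistry: the SMILES is read as the (4S,5R,8S,9R,13E) isomer in terpenoid (halimane) numbering, which is used for skeleton atoms throughout (C4 bears CH3 and the C19 carboxyl, C5 is the ring-fusion CH, C1=C10 is the ring alkene, C8 bears CH3, C9 bears CH3 and the C11–C15 chain); the five starting materials are assumed to be purchasable.

**Route**

Step 1
Reactants: 1 (S)-but-3-yn-2-ol
Product: 2 (S)-pent-3-yn-2-ol
Conditions: n-BuLi (2.1 equiv), THF, −78 → 0 °C; MeI (1.0 equiv), DMPU, −78 °C → rt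
Reagents that add atoms: iodomethane, CI
Why: C-alkylation of the alkoxide–acetylide dianion should occur at the far more nucleophilic acetylide carbon, and the carbinol stereocentre is not touched.

Step 2
Reactants: 2 (S)-pent-3-yn-2-ol
Product: 3 (2S,3Z)-pent-3-en-2-ol
Conditions: H2 (1 atm), Pd/CaCO3–Pb(OAc)2 (Lindlar catalyst), quinoline, pentane, rt
Reagents that add atoms: none
Why: Lindlar semihydrogenation adds H2 syn and should stop at the Z alkene.

Step 3
Reactants: 3 (2S,3Z)-pent-3-en-2-ol; 4 methyl 2-methyl-3-oxobutanoate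
Product: 5 (2S,3Z)-pent-3-en-2-yl 2-methyl-3-oxobutanoate (epimeric at the acyl α-carbon)
Conditions: DMAP (0.2 equiv), toluene, 4 Å molecular sieves, 110 °C (methanol removed)
Reagents that add atoms: none
Why: DMAP-catalysed transesterification of a β-keto ester (acylketene pathway) is driven by loss of methanol and leaves the carbinol centre and the Z alkene untouched; the epimeric α-carbon is erased in step 4.

Step 4
Reactants: 5 (2S,3Z)-pent-3-en-2-yl 2-methyl-3-oxobutanoate
Product: 7 methyl (2R,3S,4E)-2-acetyl-2,3-dimethylhex-4-enoate, via keto acid 6 (not isolated)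
Conditions: LDA (2.3 equiv), THF, −78 → 60 °C; 1 M HCl, 0 °C; then TMSCHN2, toluene/MeOH, 0 °C
Reagents that add atoms: (trimethylsilyl)diazomethane, C[Si](C)(C)C=[N+]=[N-]
Why: Dianionic Carroll rearrangement (ester-enolate [3,3] shift) through a chair in which the lithium-chelated enolate holds the acetyl group cis to O–Li, the carbinol methyl is equatorial and the Z-alkene methyl is axial, so the (S) carbinol centre is transferred to C9 (quaternary, R) and C8 (S) with an E-propenyl group, and cold esterification of the β-keto acid prevents decarboxylation.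

Step 5
Reactants: 7 methyl (2R,3S,4E)-2-acetyl-2,3-dimethylhex-4-enoate
Product: 8 methyl (2R,3S,4E)-2,3-dimethyl-2-[1-(trifluoromethylsulfonyloxy)ethenyl]hex-4-enoate
Conditions: KN(SiMe3)2, THF, −78 °C; PhNTf2, −78 → 0 °C
Reagents that add atoms: N-phenylbis(trifluoromethanesulfonimide), O=S(=O)(N(c1ccccc1)S(=O)(=O)C(F)(F)F)C(F)(F)F
Why: Enolisation is possible only at the acetyl CH3 (C9 is quaternary), so O-triflation of the kinetic enolate should give the 1,1-disubstituted enol triflate at C10 without touching C8 or C9.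

Step 6
Reactants: 8 methyl (2R,3S,4E)-2,3-dimethyl-2-[1-(trifluoromethylsulfonyloxy)ethenyl]hex-4-enoate
Product: 9 methyl (2R,3S,4E)-2,3-dimethyl-2-[1-(4,4,5,5-tetramethyl-1,3,2-dioxaborolan-2-yl)ethenyl]hex-4-enoate
Conditions: B2pin2, PdCl2(PPh3)2 (3 mol %), PPh3, KOPh, toluene, 50 °C
Reagents that add atoms: bis(pinacolato)diboron, CC1(C)OB(OC1(C)C)B1OC(C)(C)C(C)(C)O1
Why: Miyaura borylation of an alkenyl triflate with a weak phenoxide base should tolerate the ester and both alkenes.

Step 7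
Reactants: 9 methyl (2R,3S,4E)-2,3-dimethyl-2-[1-(4,4,5,5-tetramethyl-1,3,2-dioxaborolan-2-yl)ethenyl]hex-4-enoate; 10 (5R)-5-[(1R,2S,5R)-menthyloxy]furan-2(5H)-one
Product: 11 methyl (2R,3S,4E)-2,3-dimethyl-2-{1-[(2R,3S)-2-[(1R,2S,5R)-menthyloxy]-5-oxooxolan-3-yl]ethenyl}hex-4-enoate
Conditions: [Rh(cod)OH]2 (2.5 mol %), 1,4-dioxane/H2O (10:1), 50 °C
Reagents that add atoms: none
Why: Rhodium-catalysed 1,4-addition of an alkenylboronate to an unsaturated lactone, in which the alkenyl–rhodium species adds to the face anti to the γ-menthyloxy group and so sets C5 (substrate control, independent of the remote C8/C9 centres).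

Step 8
Reactants: 12 but-3-en-1-ol
Product: 13 but-3-en-1-yl trifluoromethanesulfonate
Conditions: Tf2O, 2,6-lutidine, CH2Cl2, −78 °C (used at once)
Reagents that add atoms: trifluoromethanesulfonic anhydride, O=S(=O)(OS(=O)(=O)C(F)(F)F)C(F)(F)F
Why: Standard O-triflation of a primary alcohol gives an electrophile reactive enough for a hindered lactone enolate.

Step 9
Reactants: 11 methyl (2R,3S,4E)-2,3-dimethyl-2-{1-[(2R,3S)-2-[(1R,2S,5R)-menthyloxy]-5-oxooxolan-3-yl]ethenyl}hex-4-enoate; 13 but-3-en-1-yl trifluoromethanesulfonate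
Product: 14 methyl (2R,3S,4E)-2-{1-[(2R,3S,4R)-4-(but-3-en-1-yl)-2-[(1R,2S,5R)-menthyloxy]-5-oxooxolan-3-yl]ethenyl}-2,3-dimethylhex-4-enoate
Conditions: LDA, THF, −78 °C; then 13, −78 → −30 °C
Reagents that add atoms: none
Why: Lactone enolate alkylation (the C11 ester has no α-hydrogen) should occur trans to the bulky β-alkenyl group; the configuration formed here is erased in step 10.

Step 10
Reactants: 14 methyl (2R,3S,4E)-2-{1-[(2R,3S,4R)-4-(but-3-en-1-yl)-2-[(1R,2S,5R)-menthyloxy]-5-oxooxolan-3-yl]ethenyl}-2,3-dimethylhex-4-enoate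
Product: 15 methyl (2R,3S,4E)-2-{1-[(2R,3R,4S)-4-(but-3-en-1-yl)-2-[(1R,2S,5R)-menthyloxy]-4-methyl-5-oxooxolan-3-yl]ethenyl}-2,3-dimethylhex-4-enoate
Conditions: LDA, THF/DMPU, −78 °C; MeI, −78 → −20 °C
Reagents that add atoms: iodomethane, CI
Why: In this second enolate alkylation the small electrophile enters anti to the β-alkenyl substituent, which sets quaternary C4 (S) with CH3 trans and the butenyl chain cis to the C10 substituent, as ring A requires.

Step 11
Reactants: 15 methyl (2R,3S,4E)-2-{1-[(2R,3R,4S)-4-(but-3-en-1-yl)-2-[(1R,2S,5R)-menthyloxy]-4-methyl-5-oxooxolan-3-yl]ethenyl}-2,3-dimethylhex-4-enoate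
Product: 16 methyl (2R,3S,4E)-2-{1-[(3R,4S)-4-(but-3-en-1-yl)-2-hydroxy-4-methyl-5-oxooxolan-3-yl]ethenyl}-2,3-dimethylhex-4-enoate (anomeric mixture)
Conditions: 1 M HCl, 1,4-dioxane, 50 °C
Reagents that add atoms: water, O
Why: Acid hydrolysis of the mixed acetal (pseudo-ester) releases menthol and leaves the γ-hydroxylactone, a masked C6 aldehyde and C19 acid; the hindered methyl ester and the isolated alkenes should survive dilute acid.

Step 12
Reactants: 16 methyl (2R,3S,4E)-2-{1-[(3R,4S)-4-(but-3-en-1-yl)-2-hydroxy-4-methyl-5-oxooxolan-3-yl]ethenyl}-2,3-dimethylhex-4-enoate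
Product: 17 (2S,3R)-2-(but-3-en-1-yl)-3-ethenyl-4-[(2R,3S,4E)-1-methoxy-2,3-dimethyl-1-oxohex-4-en-2-yl]-2-methylpent-4-enoic acid
Conditions: Ph3PCH3Br (3.5 equiv), KOtBu (3.4 equiv), THF, 0 °C → rt; aq. citric acid
Reagents that add atoms: methyltriphenylphosphonium bromide, C[P+](c1ccccc1)(c1ccccc1)c1ccccc1.[Br-]
Why: Wittig methylenation of the open aldehyde–carboxylate tautomer turns C6 into the vinyl group and frees C19 as the acid (now distinct from the C11 methyl ester); the hindered C5–H, flanked by quaternary C4 and C10, is not expected to epimerise at this temperature.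

Step 13
Reactants: 17 (2S,3R)-2-(but-3-en-1-yl)-3-ethenyl-4-[(2R,3S,4E)-1-methoxy-2,3-dimethyl-1-oxohex-4-en-2-yl]-2-methylpent-4-enoic acid
Product: 20 (1S,5R,6S,8aR)-5-(methoxycarbonyl)-1,5,6-trimethyl-1,2,3,5,6,8a-hexahydronaphthalene-1-carboxylic acid, via ring-B triene 18 (not isolated), via C1/C6 cyclohexene 19 (not isolated)
Conditions: (H2IMes)Cl2Ru(=CH-C6H4-2-O-i-Pr) (second-generation Hoveyda–Grubbs catalyst, 10 mol %), 1,4-benzoquinone (20 mol %), toluene (2 mM), 80 °C, argon sparge
Reagents that add atoms: none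
Why: A ruthenium alkylidene, formed at the monosubstituted C6 or C1 vinyl group, runs [2+2]/retro-[2+2] cycles that join C6 to C7 (the propenyl group on C8, propene lost) and C1 to the C10 methylidene (ethene lost). The closest known reactions are double ring-closing and ring-rearrangement metatheses of polyenes with second-generation ruthenium catalysts, including closure of trisubstituted cyclohexenes next to quaternary carbons. Ring B closes as a six-membered ring with a cis-disubstituted C6=C7 alkene and ring A as a six-membered ring with the trisubstituted C1=C10 alkene of the target. No stereocentre is formed; C4, C5, C8 and C9 are carried in unchanged and the alkene geometries are fixed by the rings. The selectivity needed is constitutional (C6 with C7, C1 with C10): pairings of the C10 methylidene with C6 or C7 would give three- or four-membered rings, and the only competing closure (C1 with C6, giving 19) expels a single olefin and can be reopened by the alkylidene at C7. With ethene and propene swept out, 20, the only product that has released two olefins, should therefore be the sink.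

Step 14
Reactants: 20 (1S,5R,6S,8aR)-5-(methoxycarbonyl)-1,5,6-trimethyl-1,2,3,5,6,8a-hexahydronaphthalene-1-carboxylic acid
Product: 21 (1S,5R,6S,8aR)-5-(methoxycarbonyl)-1,5,6-trimethyl-1,2,3,5,6,7,8,8a-octahydronaphthalene-1-carboxylic acid
Conditions: H2 (1 atm), RhCl(PPh3)3 (5 mol %), benzene/EtOH (1:1), rt
Reagents that add atoms: none
Why: Homogeneous rhodium hydrogenation should reduce the cis-disubstituted C6=C7 alkene far faster than the trisubstituted C1=C10 alkene shielded by quaternary C9, and creates no stereocentre.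

Step 15
Reactants: 21 (1S,5R,6S,8aR)-5-(methoxycarbonyl)-1,5,6-trimethyl-1,2,3,5,6,7,8,8a-octahydronaphthalene-1-carboxylic acid
Product: 22 (1S,5R,6S,8aR)-5-(hydroxymethyl)-1,5,6-trimethyl-1,2,3,5,6,7,8,8a-octahydronaphthalene-1-carboxylic acid
Conditions: LiEt3BH (4 equiv), THF, 0 °C → rt; 1 M HCl
Reagents that add atoms: none
Why: The C19 acid is deprotonated by the first equivalent and its carboxylate resists hydride, so only the hindered C11 methyl ester should be reduced to the neopentyl alcohol.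

Step 16
Reactants: 22 (1S,5R,6S,8aR)-5-(hydroxymethyl)-1,5,6-trimethyl-1,2,3,5,6,7,8,8a-octahydronaphthalene-1-carboxylic acid
Product: 23 (1S,5R,6S,8aR)-5-formyl-1,5,6-trimethyl-1,2,3,5,6,7,8,8a-octahydronaphthalene-1-carboxylic acid
Conditions: Dess–Martin periodinane, CH2Cl2, rt
Reagents that add atoms: none
Why: Dess–Martin oxidation of a primary alcohol tolerates the free acid and the alkene, and the aldehyde formed has no α-hydrogen.

Step 17
Reactants: 23 (1S,5R,6S,8aR)-5-formyl-1,5,6-trimethyl-1,2,3,5,6,7,8,8a-octahydronaphthalene-1-carboxylic acid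
Product: 24 (1S,5R,6S,8aR)-5-ethenyl-1,5,6-trimethyl-1,2,3,5,6,7,8,8a-octahydronaphthalene-1-carboxylic acid
Conditions: Ph3PCH3Br (3.5 equiv), KOtBu (3.4 equiv), THF, 0 °C → rt
Reagents that add atoms: methyltriphenylphosphonium bromide, C[P+](c1ccccc1)(c1ccccc1)c1ccccc1.[Br-]
Why: Wittig methylenation of a non-enolisable neopentyl aldehyde (one extra equivalent of ylide is consumed by the acid) gives the C11=C12 vinyl group.

Step 18
Reactants: 25 ethyl 3-oxobutanoate
Product: 26 ethyl (2E)-3-(trifluoromethylsulfonyloxy)but-2-enoate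
Conditions: Tf2O, aq. Me4NOH, hexanes, 5 °C
Reagents that add atoms: trifluoromethanesulfonic anhydride, O=S(=O)(OS(=O)(=O)C(F)(F)F)C(F)(F)F
Why: With the non-chelating tetramethylammonium counter-ion the enolate is triflated in its extended form, which should give the E enol triflate (triflate trans to the ester).

Step 19
Reactants: 24 (1S,5R,6S,8aR)-5-ethenyl-1,5,6-trimethyl-1,2,3,5,6,7,8,8a-octahydronaphthalene-1-carboxylic acid; 26 ethyl (2E)-3-(trifluoromethylsulfonyloxy)but-2-enoate
Product: 28 (1S,5R,6S,8aR)-5-[(3E)-5-ethoxy-3-methyl-5-oxopent-3-en-1-yl]-1,5,6-trimethyl-1,2,3,5,6,7,8,8a-octahydronaphthalene-1-carboxylic acid, via B-alkyl-9-BBN adduct 27 (not isolated)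
Conditions: 9-BBN (2.6 equiv), THF, rt; then 26, Pd(dppf)Cl2 (5 mol %), aq. K3PO4, DMF, rt
Reagents that add atoms: none
Why: 9-BBN hydroborates only the monosubstituted vinyl group, at its terminus (the hindered C1=C10 alkene is inert), and the B-alkyl Suzuki–Miyaura coupling proceeds with retention at the enol triflate, fixing the 13E geometry.

Step 20
Reactants: 28 (1S,5R,6S,8aR)-5-[(3E)-5-ethoxy-3-methyl-5-oxopent-3-en-1-yl]-1,5,6-trimethyl-1,2,3,5,6,7,8,8a-octahydronaphthalene-1-carboxylic acid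
Product: 29 (1S,5R,6S,8aR)-5-[(3E)-5-hydroxy-3-methylpent-3-en-1-yl]-1,5,6-trimethyl-1,2,3,5,6,7,8,8a-octahydronaphthalene-1-carboxylic acid
Conditions: i-Bu2AlH (4 equiv), CH2Cl2, −78 °C; Rochelle salt
Reagents that add atoms: none
Why: 1,2-Reduction of the enoate by i-Bu2AlH at low temperature gives the allylic alcohol, while the C19 acid is held as an unreactive aluminium carboxylate.

Step 21
Reactants: 29 (1S,5R,6S,8aR)-5-[(3E)-5-hydroxy-3-methylpent-3-en-1-yl]-1,5,6-trimethyl-1,2,3,5,6,7,8,8a-octahydronaphthalene-1-carboxylic acid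
Product: 30 (1S,5R,6S,8aR)-5-[(3E)-5-acetoxy-3-methylpent-3-en-1-yl]-1,5,6-trimethyl-1,2,3,5,6,7,8,8a-octahydronaphthalene-1-carboxylic acid (CNP0276297.2)
Conditions: Ac2O, pyridine, DMAP (cat.), CH2Cl2, 0 °C → rt; then aq. NaHCO3/THF, acidify
Reagents that add atoms: acetic anhydride, CC(=O)OC(C)=O
Why: O-Acetylation of the primary allylic alcohol; any mixed anhydride at the hindered C19 acid is hydrolysed in the aqueous work-up.

**Compound list**

1 | (S)-but-3-yn-2-ol | O[C@@H](C)C#C | starting material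
2 | (S)-pent-3-yn-2-ol | O[C@@H](C)C#CC | intermediate
3 | (2S,3Z)-pent-3-en-2-ol | O[C@@H](C)/C=C\C | intermediate
4 | methyl 2-methyl-3-oxobutanoate | COC(=O)C(C)C(C)=O | starting material
5 | (2S,3Z)-pent-3-en-2-yl 2-methyl-3-oxobutanoate | CC(=O)C(C)C(=O)O[C@@H](C)/C=C\C | intermediate
6 | (2R,3S,4E)-2-acetyl-2,3-dimethylhex-4-enoic acid | OC(=O)[C@@](C)(C(C)=O)[C@@H](C)/C=C/C | intermediate (not isolated)
7 | methyl (2R,3S,4E)-2-acetyl-2,3-dimethylhex-4-enoate | COC(=O)[C@@](C)(C(C)=O)[C@@H](C)/C=C/C | intermediate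
8 | methyl (2R,3S,4E)-2,3-dimethyl-2-[1-(trifluoromethylsulfonyloxy)ethenyl]hex-4-enoate | COC(=O)[C@@](C)(C(=C)OS(=O)(=O)C(F)(F)F)[C@@H](C)/C=C/C | intermediate
9 | methyl (2R,3S,4E)-2,3-dimethyl-2-[1-(4,4,5,5-tetramethyl-1,3,2-dioxaborolan-2-yl)ethenyl]hex-4-enoate | COC(=O)[C@@](C)(C(=C)B1OC(C)(C)C(C)(C)O1)[C@@H](C)/C=C/C | intermediate
10 | (5R)-5-[(1R,2S,5R)-menthyloxy]furan-2(5H)-one | O=C1C=C[C@H](O[C@@H]2C[C@H](C)CC[C@H]2C(C)C)O1 | starting material
11 | methyl (2R,3S,4E)-2,3-dimethyl-2-{1-[(2R,3S)-2-[(1R,2S,5R)-menthyloxy]-5-oxooxolan-3-yl]ethenyl}hex-4-enoate | COC(=O)[C@@](C)(C(=C)[C@H]1[C@H](O[C@@H]2C[C@H](C)CC[C@H]2C(C)C)OC(=O)C1)[C@@H](C)/C=C/C | intermediate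
12 | but-3-en-1-ol | C=CCCO | starting material
13 | but-3-en-1-yl trifluoromethanesulfonate | C=CCCOS(=O)(=O)C(F)(F)F | intermediate
14 | methyl (2R,3S,4E)-2-{1-[(2R,3S,4R)-4-(but-3-en-1-yl)-2-[(1R,2S,5R)-menthyloxy]-5-oxooxolan-3-yl]ethenyl}-2,3-dimethylhex-4-enoate | COC(=O)[C@@](C)(C(=C)[C@H]1[C@H](O[C@@H]2C[C@H](C)CC[C@H]2C(C)C)OC(=O)[C@@H]1CCC=C)[C@@H](C)/C=C/C | intermediate
15 | methyl (2R,3S,4E)-2-{1-[(2R,3R,4S)-4-(but-3-en-1-yl)-2-[(1R,2S,5R)-menthyloxy]-4-methyl-5-oxooxolan-3-yl]ethenyl}-2,3-dimethylhex-4-enoate | COC(=O)[C@@](C)(C(=C)[C@H]1[C@H](O[C@@H]2C[C@H](C)CC[C@H]2C(C)C)OC(=O)[C@@]1(C)CCC=C)[C@@H](C)/C=C/C | intermediate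
16 | methyl (2R,3S,4E)-2-{1-[(3R,4S)-4-(but-3-en-1-yl)-2-hydroxy-4-methyl-5-oxooxolan-3-yl]ethenyl}-2,3-dimethylhex-4-enoate (anomeric mixture; ring-chain tautomer of the C6 aldehyde–C19 acid) | COC(=O)[C@@](C)(C(=C)[C@H]1C(O)OC(=O)[C@@]1(C)CCC=C)[C@@H](C)/C=C/C | intermediate
17 | (2S,3R)-2-(but-3-en-1-yl)-3-ethenyl-4-[(2R,3S,4E)-1-methoxy-2,3-dimethyl-1-oxohex-4-en-2-yl]-2-methylpent-4-enoic acid | COC(=O)[C@@](C)(C(=C)[C@@H](C=C)[C@@](C)(C(=O)O)CCC=C)[C@@H](C)/C=C/C | intermediate
18 | (2S)-2-[(1R,4S,5R)-5-(methoxycarbonyl)-4,5-dimethyl-6-methylidenecyclohex-2-en-1-yl]-2-methylhex-5-enoic acid (ring B closed, ring A open) | COC(=O)[C@@]1(C)C(=C)[C@H]([C@@](C)(C(=O)O)CCC=C)C=C[C@@H]1C | intermediate (not isolated)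
19 | methyl (2R,3S,4E)-2-{1-[(1R,6S)-6-carboxy-6-methylcyclohex-2-en-1-yl]ethenyl}-2,3-dimethylhex-4-enoate (C1 joined to C6) | COC(=O)[C@@](C)(C(=C)[C@H]1C=CCC[C@]1(C)C(=O)O)[C@@H](C)/C=C/C | intermediate (not isolated)
20 | (1S,5R,6S,8aR)-5-(methoxycarbonyl)-1,5,6-trimethyl-1,2,3,5,6,8a-hexahydronaphthalene-1-carboxylic acid | COC(=O)[C@@]1(C)C2=CCC[C@](C)(C(=O)O)[C@@H]2C=C[C@@H]1C | intermediate
21 | (1S,5R,6S,8aR)-5-(methoxycarbonyl)-1,5,6-trimethyl-1,2,3,5,6,7,8,8a-octahydronaphthalene-1-carboxylic acid | COC(=O)[C@@]1(C)C2=CCC[C@](C)(C(=O)O)[C@@H]2CC[C@@H]1C | intermediate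
22 | (1S,5R,6S,8aR)-5-(hydroxymethyl)-1,5,6-trimethyl-1,2,3,5,6,7,8,8a-octahydronaphthalene-1-carboxylic acid | OC[C@@]1(C)C2=CCC[C@](C)(C(=O)O)[C@@H]2CC[C@@H]1C | intermediate
23 | (1S,5R,6S,8aR)-5-formyl-1,5,6-trimethyl-1,2,3,5,6,7,8,8a-octahydronaphthalene-1-carboxylic acid | O=C[C@@]1(C)C2=CCC[C@](C)(C(=O)O)[C@@H]2CC[C@@H]1C | intermediate
24 | (1S,5R,6S,8aR)-5-ethenyl-1,5,6-trimethyl-1,2,3,5,6,7,8,8a-octahydronaphthalene-1-carboxylic acid | C=C[C@@]1(C)C2=CCC[C@](C)(C(=O)O)[C@@H]2CC[C@@H]1C | intermediate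
25 | ethyl 3-oxobutanoate | CCOC(=O)CC(C)=O | starting material
26 | ethyl (2E)-3-(trifluoromethylsulfonyloxy)but-2-enoate | CCOC(=O)/C=C(\C)OS(=O)(=O)C(F)(F)F | intermediate
27 | B-alkyl-9-BBN adduct of 24 (boron on C12; carboxyl held as its 9-BBN acyloxyborane) | C1CC2CCCC(C1)B2CC[C@@]3(C)C4=CCC[C@](C)(C(=O)OB5C6CCCC5CCC6)[C@@H]4CC[C@@H]3C | intermediate (not isolated)
28 | (1S,5R,6S,8aR)-5-[(3E)-5-ethoxy-3-methyl-5-oxopent-3-en-1-yl]-1,5,6-trimethyl-1,2,3,5,6,7,8,8a-octahydronaphthalene-1-carboxylic acid | CCOC(=O)/C=C(\C)CC[C@@]1(C)C2=CCC[C@](C)(C(=O)O)[C@@H]2CC[C@@H]1C | intermediate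
29 | (1S,5R,6S,8aR)-5-[(3E)-5-hydroxy-3-methylpent-3-en-1-yl]-1,5,6-trimethyl-1,2,3,5,6,7,8,8a-octahydronaphthalene-1-carboxylic acid | OC/C=C(\C)CC[C@@]1(C)C2=CCC[C@](C)(C(=O)O)[C@@H]2CC[C@@H]1C | intermediate
30 | (1S,5R,6S,8aR)-5-[(3E)-5-acetoxy-3-methylpent-3-en-1-yl]-1,5,6-trimethyl-1,2,3,5,6,7,8,8a-octahydronaphthalene-1-carboxylic acid | CC(=O)OC/C=C(\C)CC[C@@]1(C)C2=CCC[C@](C)(C(=O)O)[C@@H]2CC[C@@H]1C | target

**Step count and risks**

Total: 21 steps. Longest linear sequence: 19 steps (steps 1–7, 9–17 and 19–21).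

Steps most likely to fail:

1. Step 13 (double ring-closing metathesis). The cascade may stall at a monocyclic stage: the fast closure of C1 onto C6 may not be reopened, or the hindered C10 methylidene between quaternary C9 and tertiary C5 may not engage; ruthenium hydride may also migrate alkenes. The fallback closes the rings one at a time and sets out from 15. Ring-closing metathesis of the butenyl chain with the C10 methylidene (same ruthenium catalyst, toluene, 80 °C), with C6 still locked in the acetal so that no C1/C6 closure is possible, should give the cis-fused bicyclic lactone acetal F1. Hydrolysis (1 M HCl, 1,4-dioxane, 50 °C) should give the hydroxylactone F2, and Wittig methylenation (Ph3PCH3Br, KOtBu, THF) the ring-A triene acid F3. A single ring-closing metathesis of the C6 vinyl group with the C7 propenyl group then forms C6=C7, and the route is rejoined at 20.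

2. Step 7 (rhodium-catalysed 1,4-addition). Transmetalation and insertion of the α-quaternary alkenyl group may be slow, so that protodeboronation or hydrolytic opening of the pseudo-ester competes. The fallback uses an organocopper conjugate addition and sets out from 8. Triflate–iodide exchange (NaI, Ni(OAc)2·4H2O, cod, DMA/THF, rt) should give the alkenyl iodide F4. Iodine–magnesium exchange (i-PrMgCl·LiCl, THF, −40 °C) should give the ester-tolerant alkenylmagnesium chloride F5, which is added to 10 with CuBr·SMe2 (10 mol %) at −78 → −40 °C, again anti to the menthyloxy group. The route is rejoined at 11.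

3. Step 4 (dianionic Carroll rearrangement). The dianion may decompose before the congested C8–C9 bond forms, part of the reaction may pass through a boat and erode the C8/C9 ratio, or the β-keto acid may decarboxylate before esterification. The fallback replaces the sigmatropic step by an intermolecular Tsuji–Trost allylation and sets out from 3 together with 4. Acylation of 3 (ClCO2Me, pyridine, CH2Cl2, 0 °C) should give the methyl carbonate F6. Palladium-catalysed asymmetric allylic alkylation of 4 with F6 (Pd2(dba)3, the enantiomer of N,N'-(cyclohexane-1,2-diyl)bis(2-diphenylphosphinobenzamide) that delivers the 3S centre, Cs2CO3, CH2Cl2) proceeds through the symmetrical 1,3-dimethylallyl palladium intermediate. It should give the E-propenyl keto ester directly, with the C9 epimer to be removed by chromatography, and the route is rejoined at 7.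

**Further compounds**

F1 | step 13 | methyl (2R,3S,4E)-2,3-dimethyl-2-{(3R,3aR,7aS)-3-[(1R,2S,5R)-menthyloxy]-7a-methyl-1-oxo-1,3,3a,6,7,7a-hexahydro-2-benzofuran-4-yl}hex-4-enoate | COC(=O)[C@@](C)(C1=CCC[C@]2(C)C(=O)O[C@@H](O[C@@H]3C[C@H](C)CC[C@H]3C(C)C)[C@H]12)[C@@H](C)/C=C/C
F2 | step 13 | methyl (2R,3S,4E)-2-[(3aR,7aS)-3-hydroxy-7a-methyl-1-oxo-1,3,3a,6,7,7a-hexahydro-2-benzofuran-4-yl]-2,3-dimethylhex-4-enoate (anomeric mixture) | COC(=O)[C@@](C)(C1=CCC[C@]2(C)C(=O)OC(O)[C@H]12)[C@@H](C)/C=C/C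
F3 | step 13 | (1S,2R)-2-ethenyl-3-[(2R,3S,4E)-1-methoxy-2,3-dimethyl-1-oxohex-4-en-2-yl]-1-methylcyclohex-3-ene-1-carboxylic acid | COC(=O)[C@@](C)(C1=CCC[C@](C)(C(=O)O)[C@@H]1C=C)[C@@H](C)/C=C/C
F4 | step 7 | methyl (2S,3S,4E)-2-(1-iodoethenyl)-2,3-dimethylhex-4-enoate | COC(=O)[C@@](C)(C(=C)I)[C@@H](C)/C=C/C
F5 | step 7 | {1-[(2S,3S,4E)-1-methoxy-2,3-dimethyl-1-oxohex-4-en-2-yl]ethenyl}magnesium chloride | COC(=O)[C@@](C)(C(=C)[Mg]Cl)[C@@H](C)/C=C/C
F6 | step 4 | methyl (2S,3Z)-pent-3-en-2-yl carbonate | COC(=O)O[C@@H](C)/C=C\C
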